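The ratio of isomer of the product to gross target is what to watch in these flasks. Gross target here means target plus half the side product, each side product being taken to have consumed one target. At 20.0 min the ratio reads 0.126 in the amber run, charged with 0.089 M of reagent, and 0.673 in the red run, charged with 0.25 M.

all flasks: substrate 0.12 M

| charge | reagent | remark | time |
|---|---|---|---|
| amber | 0.089 M | run made earlier |  |
| red | 0.25 M | run made earlier |  |
| eta | 0.0600 M |  | 20 min |
| gamma | 0.180 M |  | 20 min |

| run | time / min | target / % | substrate / % | isomer of the product / % | tautomer / % | side product / % |
|---|---|---|---|---|---|---|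
| amber | 2.00 | 17 | 75 | 4 | 0 | 3 |
| amber | 5.00 | 27 | 47 | 6 | 1 | 15 |
| amber | 10.0 | 41 | 21 | 11 | 1 | 30 |
| amber | 15.0 | 43 | 10 | 10 | 0 | 39 |
| amber | 20.0 | 43 | 6 | 8 | 4 | 41 |
| red | 4.00 | 25 | 45 | 23 | 0 | 10 |
| red | 8.00 | 35 | 21 | 27 | 0 | 16 |
| red | 12.0 | 38 | 7 | 29 | 0 | 21 |
| red | 15.0 | 37 | 5 | 33 | 0 | 24 |
| red | 20.0 | 39 | 3 | 35 | 0 | 26 |

(standard deviation of a reading: 1.5 percentage points)
* which of these there is most of at the end, counted by the substrate in it, eta (isomer of the product / target / side product / substrate / tautomer)
* which of these there is most of at the end, counted by the substrate in it, gamma (isomer of the product / target / side product / substrate / tautomer)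
* final amount of the leader among these, as a percentage of the substrate charged, in eta
* final amount of the leader among these, as a percentage of the substrate charged, in gamma
- percent here means substrate units held: one side product counts as two

The reagent curve is replaced by its mean, the midpoint between charge and end. In the red run at 20.0 min:

ratio = 0.673
reagent used per substrate charged = 87.0 %
mean reagent = 0.198 M
branching slope = 3.40 L mol⁻¹

This branching slope, the ratio per unit of mean reagent, is read from single readings and carries their scatter. In the amber run at 10.0 min the reading gives 0.196 and the slope 0.166; with a scatter of 1.5 percentage points on each reading, that gap lies within what the readings carry, so it puts no size on the error of the mean.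

With the red run's use, gamma should end near a ratio of 0.435.

The forecast puts side product first in eta at 40 % and target first in gamma at 41 %, having read that the ratio “rises with reagent, about 3.4 per M”.

The flasks give side product at 39.9 % in eta and target at 42.1 % in gamma. Eta ends with 0 % of its reagent and 20.1 % tautomer. Its mean reagent is therefore the midpoint of charge and zero, so the slope gives a ratio of 0.102 and isomer of the product at 4.63 %; the flask holds 4.47 %.

    substrate ⇌ tautomer (K = 2.50, k = 0.00181 s⁻¹)
    substrate + reagent → isomer of the product (k = 0.00589 L mol⁻¹ s⁻¹)
    reagent + tautomer → target (k = 8.49 L mol⁻¹ s⁻¹)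
    substrate + target → side product (k = 0.0175 L mol⁻¹ s⁻¹)

For one more flask, like gamma but with 0.030 M of substrate, the slope gives 0.561, taking reagent use as the substrate charge. The computed ratio there is 0.541.

The runs come from a simulation with constants of no real substance; the scatter is artificial.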